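The target is (2S)-5-hydroxy-2-(4-hydroxyphenyl)-6,7-dimethoxy-8-prenylchroman-4-one; the route below reaches it in seven linear steps.

Everything rests on opening ring C at the O1–C2 bond. C2 is benzylic to ring B and β to the C4 ketone, and O1 sits on C8a next to the acyl-bearing C4a, so ring C is the oxa-Michael adduct of a 2'-hydroxychalcone. The precursor is that chalcone with a temporary tert-butyl ester on the α-carbon (future C3), the prenyl group already on the future C8, and the future C5 oxygen kept as a methyl ether so that only O1–H can add. One operation closes ring C under a cinchona thiourea, sets C2 as S, and then strips the ester and the ring B tert-butyl ether with acid.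

Key step: step 6

Remark on the chemistry: the two pseudoenantiomeric cinchona thioureas give opposite enantiomers; the quinidine-derived one is assumed to deliver (2S), and the quinine-derived one would replace it unchanged if the sense proved opposite. Compound 9 is used as its E/Z mixture; compounds 1, 2 and 8 are commercial.

Step 1
Reactants: 1 1-(2-hydroxy-4,5,6-trimethoxyphenyl)ethan-1-one; 2 3-chloro-3-methylbut-1-yne
Product: 3 1-[2,3,4-trimethoxy-6-(2-methylbut-3-yn-2-yloxy)phenyl]ethan-1-one
Conditions: DBU, CuCl2·2H2O (1 mol %), MeCN, 0 °C → rt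
Reagents that add atoms: none
Why: Copper-catalysed propargylic etherification of a phenol (through a copper acetylide/allenylidene, so the phenoxide made by DBU attacks the tertiary carbon) should put the 1,1-dimethylpropargyl group on the only free hydroxyl; no stereocentre is formed.

Step 2
Reactants: 3 1-[2,3,4-trimethoxy-6-(2-methylbut-3-yn-2-yloxy)phenyl]ethan-1-one
Product: 4 1-[2,3,4-trimethoxy-6-(2-methylbut-3-en-2-yloxy)phenyl]ethan-1-one
Conditions: H2 (1 atm), Pd/CaCO3 poisoned with Pb(OAc)2, quinoline, EtOAc, rt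
Reagents that add atoms: none
Why: Lindlar semi-hydrogenation should stop at the terminal alkene on the poisoned palladium surface, the aryl ketone and the aryl ethers being inert to it.

Step 3
Reactants: 4 1-[2,3,4-trimethoxy-6-(2-methylbut-3-en-2-yloxy)phenyl]ethan-1-one
Product: 5 1-[2-hydroxy-4,5,6-trimethoxy-3-(3-methylbut-2-en-1-yl)phenyl]ethan-1-one
Conditions: PhMe, 110 °C (sealed tube)
Reagents that add atoms: none
Why: Aromatic Claisen rearrangement: the [3,3] shift should deliver the allyl unit, inverted to a 3-methylbut-2-enyl (prenyl) group, to the only ortho carbon that bears hydrogen, and tautomerisation restores the phenol, now hydrogen-bonded to the acetyl group.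

Step 4
Reactants: 5 1-[2-hydroxy-4,5,6-trimethoxy-3-(3-methylbut-2-en-1-yl)phenyl]ethan-1-one
Product: 7 tert-butyl 3-[2-hydroxy-4,5,6-trimethoxy-3-(3-methylbut-2-en-1-yl)phenyl]-3-oxopropanoate, via aryl tert-butyl carbonate 6 (not isolated)
Conditions: Boc2O (1.1 equiv), DMAP (10 mol %), THF, rt; then LiN(SiMe3)2 (3.3 equiv), −78 → 0 °C; AcOH quench
Reagents that add atoms: di-tert-butyl dicarbonate, CC(C)(C)OC(=O)OC(=O)OC(C)(C)C
Why: DMAP-catalysed O-acylation should give carbonate 6, whose methyl ketone lithium enolate attacks the neighbouring carbonate carbonyl through a six-membered tetrahedral intermediate that expels the phenoxide rather than tert-butoxide (Baker–Venkataraman-type O-to-C acyl transfer), so the ester lands on the α-carbon and the phenol is free again.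

Step 5
Reactants: 7 tert-butyl 3-[2-hydroxy-4,5,6-trimethoxy-3-(3-methylbut-2-en-1-yl)phenyl]-3-oxopropanoate; 8 4-(tert-butoxy)benzaldehyde
Product: 9 tert-butyl 3-(4-tert-butoxyphenyl)-2-[2-hydroxy-4,5,6-trimethoxy-3-(3-methylbut-2-en-1-yl)benzoyl]prop-2-enoate (E/Z mixture)
Conditions: piperidine (20 mol %), AcOH (20 mol %), 4 Å molecular sieves, PhMe, rt → 40 °C
Reagents that add atoms: none
Why: Knoevenagel condensation of the active methylene group with the aldehyde under piperidinium acetate catalysis with removal of water; the buffered medium and the hydrogen bond of the phenol to the ketone should keep premature ring closure low.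

Step 6
Reactants: 9 tert-butyl 3-(4-tert-butoxyphenyl)-2-[2-hydroxy-4,5,6-trimethoxy-3-(3-methylbut-2-en-1-yl)benzoyl]prop-2-enoate
Product: 12 (2S)-2-(4-hydroxyphenyl)-5,6,7-trimethoxy-8-(3-methylbut-2-en-1-yl)chroman-4-one, via chromanone tert-butyl ester 10 (not isolated), via chromanone carboxylic acid 11 (not isolated)
Conditions: quinidine-derived 9-epi-amino thiourea bearing a 3,5-bis(trifluoromethyl)phenyl group (10 mol %), PhMe, −25 °C; then TsOH·H2O (1.5 equiv), 80 °C
Reagents that add atoms: none
Why: The quinuclidine nitrogen of the bifunctional catalyst should deprotonate the one free phenol of 9 while its thiourea hydrogen-bonds the β-keto ester, and the phenoxide oxygen (future O1) adds to the benzylidene carbon (future C2) in an intramolecular oxa-Michael addition that gives ester 10. The closest known reaction type is the cinchona-thiourea-catalysed oxa-conjugate addition of 2-hydroxyaryl alkylidene β-keto tert-butyl esters, followed by acid decarboxylation in the same flask, to give flavanones. Ring C closes in the 6-endo-trig mode. C2 is set by the catalyst, which holds the alkylidene through the thiourea and delivers the phenoxide to one face of it, whereas C3 of 10 is of no consequence because it becomes a CH2 group on decarboxylation. The step needs regioselectivity between the two oxygens ortho to the acyl carbon and enough electrophilicity in an electron-rich 4-alkoxybenzylidene: the first is secured by the substrate, in which the future C5 oxygen is a methyl ether and only the hydroxyl next to the prenyl-bearing carbon is free, and the second by the α-ester, which also suppresses the retro-addition that erodes ee in unactivated chalcones. TsOH should then remove the tert-butyl ester and the tert-butyl aryl ether as 2-methylpropene, acid 11 loses CO2, and neither C2 (no base present) nor the prenyl group (no free hydroxyl ortho to it) has an easy path to react.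

Step 7
Reactants: 12 (2S)-2-(4-hydroxyphenyl)-5,6,7-trimethoxy-8-(3-methylbut-2-en-1-yl)chroman-4-one
Product: 13 (2S)-5-hydroxy-2-(4-hydroxyphenyl)-6,7-dimethoxy-8-(3-methylbut-2-en-1-yl)chroman-4-one
Conditions: MgI2·OEt2 (5 equiv), THF, 60 °C; then H2O
Reagents that add atoms: none
Why: Chelation-controlled Lewis acid demethylation: magnesium binds the C4 carbonyl oxygen and the peri C5 methoxy oxygen in a six-membered chelate, so iodide should attack that methyl group alone in an SN2 step, while the C6 and C7 methoxy groups, the prenyl alkene and the C2 centre are left alone under these non-basic conditions.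

Compound list

1 | 1-(2-hydroxy-4,5,6-trimethoxyphenyl)ethan-1-one | CC(=O)c1c(O)cc(OC)c(OC)c1OC | starting material
2 | 3-chloro-3-methylbut-1-yne | C#CC(C)(C)Cl | starting material
3 | 1-[2,3,4-trimethoxy-6-(2-methylbut-3-yn-2-yloxy)phenyl]ethan-1-one | CC(=O)c1c(OC(C)(C)C#C)cc(OC)c(OC)c1OC | intermediate
4 | 1-[2,3,4-trimethoxy-6-(2-methylbut-3-en-2-yloxy)phenyl]ethan-1-one | CC(=O)c1c(OC(C)(C)C=C)cc(OC)c(OC)c1OC | intermediate
5 | 1-[2-hydroxy-4,5,6-trimethoxy-3-(3-methylbut-2-en-1-yl)phenyl]ethan-1-one | CC(=O)c1c(O)c(CC=C(C)C)c(OC)c(OC)c1OC | intermediate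
6 | 2-acetyl-3,4,5-trimethoxy-6-(3-methylbut-2-en-1-yl)phenyl tert-butyl carbonate | CC(=O)c1c(OC(=O)OC(C)(C)C)c(CC=C(C)C)c(OC)c(OC)c1OC | intermediate (not isolated)
7 | tert-butyl 3-[2-hydroxy-4,5,6-trimethoxy-3-(3-methylbut-2-en-1-yl)phenyl]-3-oxopropanoate | CC(C)(C)OC(=O)CC(=O)c1c(O)c(CC=C(C)C)c(OC)c(OC)c1OC | intermediate
8 | 4-(tert-butoxy)benzaldehyde | CC(C)(C)Oc1ccc(C=O)cc1 | starting material
9 | tert-butyl 3-(4-tert-butoxyphenyl)-2-[2-hydroxy-4,5,6-trimethoxy-3-(3-methylbut-2-en-1-yl)benzoyl]prop-2-enoate (E/Z mixture) | CC(C)(C)OC(=O)C(=Cc1ccc(OC(C)(C)C)cc1)C(=O)c1c(O)c(CC=C(C)C)c(OC)c(OC)c1OC | intermediate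
10 | tert-butyl (2S)-2-(4-tert-butoxyphenyl)-5,6,7-trimethoxy-8-(3-methylbut-2-en-1-yl)-4-oxochromane-3-carboxylate (C3 epimers and enol) | COc1c(OC)c2c(c(CC=C(C)C)c1OC)O[C@H](c1ccc(OC(C)(C)C)cc1)C(C(=O)OC(C)(C)C)C2=O | intermediate (not isolated)
11 | (2S)-2-(4-hydroxyphenyl)-5,6,7-trimethoxy-8-(3-methylbut-2-en-1-yl)-4-oxochromane-3-carboxylic acid | COc1c(OC)c2c(c(CC=C(C)C)c1OC)O[C@H](c1ccc(O)cc1)C(C(=O)O)C2=O | intermediate (not isolated)
12 | (2S)-2-(4-hydroxyphenyl)-5,6,7-trimethoxy-8-(3-methylbut-2-en-1-yl)chroman-4-one | COc1c(OC)c2c(c(CC=C(C)C)c1OC)O[C@H](c1ccc(O)cc1)CC2=O | intermediate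
13 | (2S)-5-hydroxy-2-(4-hydroxyphenyl)-6,7-dimethoxy-8-(3-methylbut-2-en-1-yl)chroman-4-one | COc1c(O)c2c(c(CC=C(C)C)c1OC)O[C@H](c1ccc(O)cc1)CC2=O | target

Total steps: 7. Longest linear sequence: 7 steps (1 to 13).

Steps most likely to fail

Step 6. The conjugate addition may be slow or poorly face-selective, because the benzylidene is electron-rich and the aroyl group is flanked by two ortho substituents, and ee may also be lost if part of 9 has already closed without the catalyst. The fallback is ring closure without asymmetric induction, followed by resolution. Setting out from 9, Et3N (20 mol %) in PhMe at rt should close ring C to racemic chromanone tert-butyl ester F1. TsOH·H2O at 80 °C should then take it through racemic chromanone carboxylic acid F2 to racemic trimethoxyflavanone F3. Preparative HPLC on an amylose tris(3,5-dimethylphenylcarbamate) phase should separate 12 from its (2R)-enantiomer F4, which can be racemised with base and resolved again. The fallback comes back to the route at 12.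

Step 7. The demethylation may erode ee through Lewis acid-assisted opening and re-closure of ring C at 60 °C, may go on to the C6 methoxy group once the C5 phenoxide is formed, or may add HI to the prenyl alkene. The fallback carries the C5 oxygen through the route as a methoxymethyl ether, which the acid stage of the ring closure removes, so that no demethylation follows ring closure. It sets out from 1 and runs as follows.
- AlCl3 in MeCN at 60 °C should cleave the methoxy group next to the acetyl group to give dihydroxy ketone F5.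
- Copper-catalysed propargylation with 2 (DBU, CuCl2·2H2O, MeCN) at the less hindered hydroxyl, the one with a CH neighbour, should give mono-propargyl ether F6.
- NaH and MOMCl in DMF at 0 °C should cap the remaining hydroxyl as MOM ether F7.
- Semi-hydrogenation as in step 2 should give allyl ether F8.
- Claisen rearrangement as in step 3 should give prenyl phenol F9.
- Boc2O/DMAP, then LiN(SiMe3)2, should give β-keto ester F11 through aryl carbonate F10.
- Knoevenagel condensation with 8 should give benzylidene F12.
- The thiourea-catalysed closure should give MOM-protected chromanone ester F13. The TsOH stage then removes the tert-butyl ester, the tert-butyl ether and the MOM group, and the resulting acid F14 loses CO2 to give 13 directly.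

The fallback comes back to the route at 13.

Step 1. The etherification may stay incomplete, because the phenoxide is hindered and its parent phenol is hydrogen-bonded to the acetyl group, or the tertiary propargyl group may be lost by elimination. The fallback brings the prenyl group in as a primary allyl ether and moves it to carbon by a [1,3] shift on an acidic surface, in place of the propargyl ether, semi-hydrogenation and Claisen sequence. Setting out from 1, prenyl bromide with K2CO3 in acetone at reflux should give prenyl ether F15. Stirring F15 with activated MgSiO3 in PhMe at rt to 60 °C should move the prenyl group to the only open ring carbon, ortho to the oxygen, to give 5. The fallback comes back to the route at 5, and steps 2 and 3 are skipped.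

Further compounds

F1 | step 6 | racemic tert-butyl 2-(4-tert-butoxyphenyl)-5,6,7-trimethoxy-8-(3-methylbut-2-en-1-yl)-4-oxochromane-3-carboxylate | COc1c(OC)c2c(c(CC=C(C)C)c1OC)OC(c1ccc(OC(C)(C)C)cc1)C(C(=O)OC(C)(C)C)C2=O
F2 | step 6 | racemic 2-(4-hydroxyphenyl)-5,6,7-trimethoxy-8-(3-methylbut-2-en-1-yl)-4-oxochromane-3-carboxylic acid | COc1c(OC)c2c(c(CC=C(C)C)c1OC)OC(c1ccc(O)cc1)C(C(=O)O)C2=O
F3 | step 6 | racemic 2-(4-hydroxyphenyl)-5,6,7-trimethoxy-8-(3-methylbut-2-en-1-yl)chroman-4-one | COc1c(OC)c2c(c(CC=C(C)C)c1OC)OC(c1ccc(O)cc1)CC2=O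
F4 | step 6 | (2R)-2-(4-hydroxyphenyl)-5,6,7-trimethoxy-8-(3-methylbut-2-en-1-yl)chroman-4-one | COc1c(OC)c2c(c(CC=C(C)C)c1OC)O[C@@H](c1ccc(O)cc1)CC2=O
F5 | step 7 | 1-(2,6-dihydroxy-3,4-dimethoxyphenyl)ethan-1-one | CC(=O)c1c(O)cc(OC)c(OC)c1O
F6 | step 7 | 1-[2-hydroxy-3,4-dimethoxy-6-(2-methylbut-3-yn-2-yloxy)phenyl]ethan-1-one | CC(=O)c1c(OC(C)(C)C#C)cc(OC)c(OC)c1O
F7 | step 7 | 1-[3,4-dimethoxy-2-(methoxymethoxy)-6-(2-methylbut-3-yn-2-yloxy)phenyl]ethan-1-one | CC(=O)c1c(OC(C)(C)C#C)cc(OC)c(OC)c1OCOC
F8 | step 7 | 1-[3,4-dimethoxy-2-(methoxymethoxy)-6-(2-methylbut-3-en-2-yloxy)phenyl]ethan-1-one | CC(=O)c1c(OC(C)(C)C=C)cc(OC)c(OC)c1OCOC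
F9 | step 7 | 1-[2-hydroxy-4,5-dimethoxy-6-(methoxymethoxy)-3-(3-methylbut-2-en-1-yl)phenyl]ethan-1-one | CC(=O)c1c(O)c(CC=C(C)C)c(OC)c(OC)c1OCOC
F10 | step 7 | 2-acetyl-4,5-dimethoxy-3-(methoxymethoxy)-6-(3-methylbut-2-en-1-yl)phenyl tert-butyl carbonate | CC(=O)c1c(OC(=O)OC(C)(C)C)c(CC=C(C)C)c(OC)c(OC)c1OCOC
F11 | step 7 | tert-butyl 3-[2-hydroxy-4,5-dimethoxy-6-(methoxymethoxy)-3-(3-methylbut-2-en-1-yl)phenyl]-3-oxopropanoate | CC(C)(C)OC(=O)CC(=O)c1c(O)c(CC=C(C)C)c(OC)c(OC)c1OCOC
F12 | step 7 | tert-butyl 3-(4-tert-butoxyphenyl)-2-[2-hydroxy-4,5-dimethoxy-6-(methoxymethoxy)-3-(3-methylbut-2-en-1-yl)benzoyl]prop-2-enoate (E/Z mixture) | CC(C)(C)OC(=O)C(=Cc1ccc(OC(C)(C)C)cc1)C(=O)c1c(O)c(CC=C(C)C)c(OC)c(OC)c1OCOC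
F13 | step 7 | tert-butyl (2S)-2-(4-tert-butoxyphenyl)-6,7-dimethoxy-5-(methoxymethoxy)-8-(3-methylbut-2-en-1-yl)-4-oxochromane-3-carboxylate | COc1c(OCOC)c2c(c(CC=C(C)C)c1OC)O[C@H](c1ccc(OC(C)(C)C)cc1)C(C(=O)OC(C)(C)C)C2=O
F14 | step 7 | (2S)-5-hydroxy-2-(4-hydroxyphenyl)-6,7-dimethoxy-8-(3-methylbut-2-en-1-yl)-4-oxochromane-3-carboxylic acid | COc1c(O)c2c(c(CC=C(C)C)c1OC)O[C@H](c1ccc(O)cc1)C(C(=O)O)C2=O
F15 | step 1 | 1-[2,3,4-trimethoxy-6-(3-methylbut-2-en-1-yloxy)phenyl]ethan-1-one | CC(=O)c1c(OCC=C(C)C)cc(OC)c(OC)c1OC
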